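Atom numbering used throughout: ring carbons C1 (CHOH), C2, C3, C4 (epoxide carbon with CH3), C5 (epoxide CH), C6 (lactone OCH), C7 (butenolide β-carbon), C8 (CH with the tiglate), C9, C10 (CH with CH3); lactone carbons C11 (α, carrying C13H2OAc) and C12 (C=O). Compound numbers are those of the steps below.

## Analysis of the target

Target 25 is a germacrane-type sesquiterpenoid: a ten-membered carbocycle (C1–C10) fused at C6/C7 to an α,β-unsaturated γ-lactone (O–C12(=O)–C11=C7, lactone oxygen on C6) and at C4/C5 to an epoxide. It has six stereocentres: C1 (S, free hydroxyl), C4 (R), C5 (S), C6 (S), C8 (S, tiglate) and C10 (R). C1 and C10 are vicinal and anti. C4, C5 and C6 are contiguous, with a cis-epoxide (C3 and C6 on the same side) and an erythro relation between the epoxide oxygen at C5 and the lactone oxygen at C6. The C1/C10 pair is insulated from the C4–C6 triad by C2–C3, and C8 is cut off from both by sp2 C7 and by C9, so no group of centres can control another. Sensitive features are the trisubstituted epoxide (acid, and attack by the C1 hydroxyl), the butenolide with its acidic C6–H, the primary allylic acetate at C13, the tiglate and the medium ring. The difficulties are therefore closure of a ten-membered ring and the setting of remote stereocentres without relay. The strategy rests on one feature: C7 is sp2 and bonded directly to the carbinol carbon C8, so a C7–metal bond on a finished butenolide can add to a C8 aldehyde and close the carbocycle while creating only the C8 stereocentre.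

## Retrosynthetic reasoning

**25 ⇒ 24 ⇒ 23 ⇒ 21 (ester C–O bonds at C13 and C8, two O–Si bonds).** The acetate and the tiglate are the groups least compatible with a low-valent metal and a metal alkoxide, so they are cut first. Only three operations then follow the ring closure: acylation of the single free hydroxyl of 21 with 22, removal of both silyl ethers from 23, and acetylation of the primary hydroxyl of 24 in preference to the hindered secondary one.

**21 ⇒ 19 (C7–C8, through alkenylchromium 20).** This is the only ring bond that joins an sp2 carbon to a carbinol carbon, so it can be made by 1,2-addition of an alkenylmetal to an aldehyde. Cutting any other ring bond would form two stereocentres during macrocyclisation or require a quaternary centre to be made in the ring. The gain is that five of the six stereocentres and every oxidation level are fixed in open-chain 19. The forward reaction must activate the C7–I bond chemoselectively, close a ten-membered ring against intermolecular coupling and set C8.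

**19 ⇒ 18 ⇒ 16 (C8 oxidation level, through borane 17).** The C8 aldehyde is traced to the terminal alkene C8=C9. This alkene is inert to everything that precedes and is the only monosubstituted alkene in 16, so anti-Markovnikov hydroboration is unambiguous; no second vinyl group has to be told apart.

**16 ⇒ 15 ⇒ 14 ⇒ 13 (O–C6 and C7–I by iodolactonisation; C11–C12 by carbonylation).** The tetrasubstituted iodoalkene is the hardest part of 19 to build with defined geometry. Closing the lactone onto an allene solves it: the ring fixes the geometry, iodine lands on C7, and C6 is set stereospecifically from the propargylic centre of 13. The lactone is made after the epoxide and not before. Closing an epoxide from a hydroxy sulfonate next to a finished butenolide would need base, and the acidic C6–H would then lead to elimination to a γ-alkylidene butenolide. The forward steps must transfer chirality centre → axis → centre and stay neutral.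

**13 ⇒ 12 ⇒ 11 ⇒ 9 + 10 (C6–C7).** Acetylide addition of 10 to epoxy aldehyde 9 brings in C7, C11 and C13. The carbonylation–lactonisation pair inverts C6, so the (6R) carbinol is needed. That is not the epimer favoured by the epoxy aldehyde, so C6 is set by catalyst-controlled reduction of ynone 12.

**9 ⇒ 8 ⇒ 7 (both epoxide C–O bonds).** Sharpless asymmetric epoxidation of Z allylic alcohol 7 sets C4 and C5 under reagent control, independent of the remote C1/C10 pair. The Z alkene guarantees the cis-epoxide.

**7 ⇒ 6 ⇒ 5 ⇒ 3 + 4 (C1–C10).** Crotylboration of aldehyde 3 with 4 sets C1 and C10 in one step and delivers the C8=C9 alkene. The acetate of the starting material protects the allylic alcohol until it is needed to direct the epoxidation.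

**3 ⇒ 1 (cleavage of the terminal trisubstituted alkene, through ozonide 2).** Neryl acetate 1 supplies C1–C6, the C4 methyl group and the Z alkene.

## Alternatives that were turned down

**Alternative 1: anionic oxy-Cope ring expansion.** The disconnection is C8–C9, with a temporary C1–C6 bond of a six-membered ring broken in the same event. An alkoxide carrying two alkenyl arms on adjacent ring carbons rearranges [3,3] to the ten-membered dienone A1.
- For: the ring is formed without a cyclisation entropy penalty, both alkene geometries follow from the chair-like transition state, and the carbon skeleton C1–C10 with both methyl groups comes from a cheap six-membered terpenoid.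
- Against: A1 carries one stereocentre (C8) only. C1, C10, C4, C5 and C6 would all have to be set on a flexible cyclodecadienone: regio- and face-selective hydration of C1=C10, epoxidation of the enone alkene, reduction at C6 and annulation of C11–C13 at C7. A 1,5-diene in a ten-membered ring is also prone to transannular cyclisation.
- Comparison: ring construction is more reliable than in the chosen route, and this point is conceded. In exchange the chosen route sets five stereocentres by reagent control on open-chain compounds and needs three steps after ring closure; A1 would need many more, each with conformational risk.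

**Alternative 2: ozonolytic unveiling of the cyclodecane.** No ring C–C bond is formed. The tetrasubstituted C1=C6 alkene at the fusion of a bicyclic precursor is cleaved to the 1,6-diketone A2.
- For: C4, C8 and C10 are set on a rigid bicycle, the ring opening itself is certain, and no high dilution is needed.
- Against: A2 has ketones at C1 and C6, a C4 carbinol, a methylene at C5 and no lactone carbons. The two ketones must be told apart. C5 must be oxidised so that an epoxide can be closed from the tertiary C4 oxygen without losing C4. The C11–C13 unit must be added at C7. Transannular hemiketal and aldol reactions of a 1,6-diketone with a tertiary alcohol in a ten-membered ring are likely.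
- Comparison: certainty of ring formation is higher than for the chosen route. The chosen route offers a precursor 19 in which epoxide, lactone and all oxidation levels are already correct, so the risk is confined to one step.

**Alternative 3: methylenation–Claisen ring expansion.** The disconnection is C2–C3, with the C5–O bond of an eight-membered lactone-derived enol ether broken. Thermal rearrangement gives cyclodecenone A3.
- For: the Z geometry at C4=C5 is enforced by the cyclic transition state, C6, C8 and C10 and the five-membered oxygen ring are in place before expansion, and no metal-mediated macrocyclisation is needed. On the C8 configuration this plan is stronger, because C8 is fixed beforehand.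
- Against: an eight-membered lactone has to be made first. After expansion, A3 still needs face-selective reduction at C1, face-selective epoxidation of C4=C5 in the ring, oxidation of the dihydrofuran methylene to the lactone carbonyl and exchange of the C8 ether for the tiglate.
- Comparison: A3 leaves C1 and the epoxide to substrate control in a medium ring. The chosen route sets these under reagent control before ring closure and leaves only C8 open, with inversion available if it comes out wrong.

Key step: step 15

Assumption: (R)-TRIP is taken to direct crotylboration to the Re face of aliphatic aldehyde 3 as it does for aryl aldehydes; if the sense were reversed, the (S)-catalyst would be used.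

## Route

Step 1
Reactants: 1 neryl acetate
Product: 3 (2Z)-3-methyl-6-oxohex-2-en-1-yl acetate (C1 aldehyde), via secondary ozonide 2 (not isolated)
Conditions: O3 (1.0 equiv, indicator dye), CH2Cl2, −78 °C; then PPh3, −78 °C → rt
Reagents that add atoms: ozone, [O-][O+]=O
Why: Ozonolysis: electrophilic ozone cleaves the electron-rich 6,7-alkene of 1 in preference to the 2,3-alkene, which is deactivated by the allylic acetate, and reduction of ozonide 2 releases the aldehyde with the Z alkene intact.

Step 2
Reactants: 3 C1 aldehyde; 4 (E)-crotylboronic acid pinacol ester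
Product: 5 (2Z,6S,7R)-6-hydroxy-3,7-dimethylnona-2,8-dien-1-yl acetate [(1S,10R) in ring numbering]
Conditions: (R)-TRIP (5 mol %), 4 Å MS, toluene, −30 °C; aqueous work-up
Reagents that add atoms: none
Why: Chiral-phosphoric-acid-catalysed crotylboration through a closed chair transition state: the E geometry of 4 fixes the anti relation of C1–OH and C10–CH3, and (R)-TRIP should direct the crotyl group to the Re face of the aldehyde, which corresponds to (1S,10R).

Step 3
Reactants: 5 homoallylic alcohol
Product: 6 (2Z,6S,7R)-3,7-dimethyl-6-(triethylsilyloxy)nona-2,8-dien-1-yl acetate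
Conditions: Et3SiCl, imidazole, CH2Cl2, 0 °C → rt
Reagents that add atoms: chlorotriethylsilane, CC[Si](Cl)(CC)CC
Why: Silylation of the secondary alcohol; the triethylsilyl ether blocks the C1 oxygen, which would otherwise attack the later C4–C5 epoxide in a 5-exo fashion.

Step 4
Reactants: 6 silyl ether acetate
Product: 7 (2Z,6S,7R)-3,7-dimethyl-6-(triethylsilyloxy)nona-2,8-dien-1-ol
Conditions: K2CO3 (0.2 equiv), MeOH, 0 °C
Reagents that add atoms: none
Why: Base-catalysed transesterification of the acetate; a secondary triethylsilyl ether is stable to catalytic carbonate in methanol at 0 °C.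

Step 5
Reactants: 7 Z allylic alcohol
Product: 8 [(2S,3R)-3-methyl-3-[(3S,4R)-4-methyl-3-(triethylsilyloxy)hex-5-en-1-yl]oxiran-2-yl]methanol [(1S,4R,5S,10R)]
Conditions: Ti(OiPr)4 (10 mol %), L-(+)-diethyl tartrate (12 mol %), t-BuOOH, 4 Å MS, CH2Cl2, −20 °C
Reagents that add atoms: tert-butyl hydroperoxide, CC(C)(C)OO
Why: Sharpless asymmetric epoxidation: the titanium–tartrate complex delivers oxygen to one face of the allylic alcohol regardless of the remote centres, and L-(+)-tartrate is the ligand that converts nerol into its (2S,3R)-epoxide, the sense needed for (4R,5S). Syn addition to the Z alkene gives the cis-epoxide, and the isolated terminal alkene is inert.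

Step 6
Reactants: 8 epoxy alcohol
Product: 9 (2R,3R)-3-methyl-3-[(3S,4R)-4-methyl-3-(triethylsilyloxy)hex-5-en-1-yl]oxirane-2-carbaldehyde (C6 aldehyde)
Conditions: Dess–Martin periodinane, pyridine, CH2Cl2, 0 °C
Reagents that add atoms: none
Why: Dess–Martin oxidation of a primary 2,3-epoxy alcohol under buffered, non-acidic conditions; the α-epoxy aldehyde is used at once.

Step 7
Reactants: 9 epoxy aldehyde; 10 tert-butyldimethyl(prop-2-yn-1-yloxy)silane
Product: 11 propargylic alcohols (both C6 epimers; C6–C7≡C11–C13H2OSi)
Conditions: 10, n-BuLi, THF, −78 °C; then 9, −78 °C; H2O quench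
Reagents that add atoms: none
Why: 1,2-Addition of a lithium acetylide to the aldehyde forms C6–C7; the epimer ratio is irrelevant because both are oxidised in the next step.

Step 8
Reactants: 11 propargylic alcohols
Product: 12 epoxy ynone (C6 ketone)
Conditions: Dess–Martin periodinane, pyridine, CH2Cl2, 0 °C → rt
Reagents that add atoms: none
Why: Dess–Martin oxidation of a propargylic alcohol to the ynone, which erases the uncontrolled C6 centre.

Step 9
Reactants: 12 epoxy ynone
Product: 13 (6R)-propargylic alcohol [(1S,4R,5S,6R,10R)]
Conditions: Ru[(S,S)-TsDPEN](p-cymene) (2 mol %), i-PrOH, rt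
Reagents that add atoms: none
Why: Noyori asymmetric transfer hydrogenation of an alkynyl ketone: the alkynyl group takes the role of the aryl group of aryl alkyl ketones and selectivity is catalyst-controlled even beside an existing stereocentre. The (S,S)-ligand should give the (6R)-alcohol, the epimer needed because steps 11 and 12 together invert C6.

Step 10
Reactants: 13 (6R)-propargylic alcohol
Product: 14 (6R)-propargylic methanesulfonate
Conditions: MsCl, Et3N, CH2Cl2, −78 → −40 °C; used crude
Reagents that add atoms: methanesulfonyl chloride, CS(Cl)(=O)=O
Why: Sulfonylation at oxygen with retention at C6.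

Step 11
Reactants: 14 propargylic methanesulfonate
Product: 15 (aR)-2,3-allenoic acid (C6H=C7=C11(C13H2OSi)–C12O2H)
Conditions: Pd(PPh3)4 (5 mol %), CO (1 atm), 2,6-lutidine, THF/H2O, rt; work-up at pH 5
Reagents that add atoms: carbon monoxide, [C-]#[O+]; water, O
Why: Palladium-catalysed carbonylation of a propargylic electrophile: zerovalent palladium attacks C11 anti to the leaving group (SN2′), carbon monoxide inserts into the allenyl–palladium bond and water cleaves the acylpalladium, so the C6 configuration is transferred to the allene axis. 2,6-Lutidine takes up the sulfonic acid and so protects the epoxide and silyl ethers.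

Step 12
Reactants: 15 allenoic acid
Product: 16 4-iodobutenolide with terminal alkene [(1S,4R,5S,6R,10R); C6 now has the spatial arrangement of the target]
Conditions: I2 (1.5 equiv), NaHCO3, MeCN, 0 °C, dark
Reagents that add atoms: iodine, II
Why: Iodolactonisation of a 2,3-allenoic acid: the iodonium ion forms on C6=C7 and the carboxylate, held on one face by the allene axis, closes 5-endo onto C6 and places iodine on C7. This axial-to-central transfer sets C6 with net inversion relative to 13; the descriptor stays R only because iodine raises the rank of C7.

Step 13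
Reactants: 16 iodobutenolide alkene
Product: 18 C8 primary alcohol, via B-alkyl-9-borabicyclononane 17 (not isolated)
Conditions: 9-BBN, THF, 0 °C → rt; then Me3NO·2H2O, THF, 50 °C
Reagents that add atoms: trimethylamine N-oxide, C[N+](C)(C)[O-]
Why: Hydroboration–oxidation: the bulky dialkylborane adds only to the monosubstituted alkene with boron at C8, leaving the tetrasubstituted electron-poor butenolide alkene, the lactone and the epoxide untouched. The amine oxide oxidises the C–B bonds without hydroxide or peroxide, which could displace the vinylogous acyl iodide.

Step 14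
Reactants: 18 C8 primary alcohol
Product: 19 seco C8 aldehyde with complete epoxide and 4-iodobutenolide (C1 triethylsilyl ether, C13 tert-butyldimethylsilyl ether)
Conditions: Dess–Martin periodinane, pyridine, CH2Cl2, 0 °C → rt
Reagents that add atoms: none
Why: Dess–Martin oxidation of the primary alcohol to the aldehyde under buffered conditions.

Step 15
Reactants: 19 seco C8 aldehyde
Product: 21 ten-membered C8 alcohol as bis-silyl ether [(1S,4R,5S,6S,8S,10R)], via alkenylchromium dichloride 20 (not isolated)
Conditions: CrCl2 (10 equiv), NiCl2 (0.1 equiv), degassed DMSO, rt, 0.003 M, slow addition of 19; then H2O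
Reagents that add atoms: none
Why: CrCl2 reduces NiCl2 to zerovalent nickel, which inserts into the C7–I bond of the vinylogous acyl iodide; transmetallation to trivalent chromium gives alkenylchromium 20, which adds to the C8 aldehyde, and the chromium alkoxide is hydrolysed on work-up (Nozaki–Hiyama–Kishi reaction). The closest known reactions are nickel/chromium-mediated macrocyclisations of alkenyl iodide–aldehydes and intermolecular additions of β-iodo enoates and β-iodo enones under the same conditions. The ten-membered carbocycle closes in the 10-exo-trig mode, the carbonyl oxygen staying outside the ring. C8 is the only new stereocentre; it is under substrate control, through the conformation that the C1–C6 chain, held by the cis-epoxide, the C6 centre and the planar butenolide, imposes on the aldehyde as it approaches C7, and its sense cannot be predicted with confidence. The step needs chemoselectivity for the C–I bond, which the neutral conditions and the high reactivity of a β-iodo enoate towards nickel secure, since epoxide, lactone and silyl ethers are inert to CrCl2. It needs ring closure to beat intermolecular coupling, which high dilution and slow addition secure. It needs the alkenylmetal to survive: the largely covalent carbon–chromium bond tolerates the β-oxygen at C6, whereas a C13 acetate would be an allylic electrophile for low-valent nickel and an acyl donor to the new C8 alkoxide, hence the silyl ether.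

Step 16
Reactants: 21 ten-membered C8 alcohol; 22 tigloyl chloride
Product: 23 C8 tiglate bis-silyl ether
Conditions: 22, Et3N, DMAP (cat.), CH2Cl2, 0 °C → rt
Reagents that add atoms: none
Why: DMAP-catalysed acylation of the secondary C8 alcohol with retention; the acid chloride keeps the E geometry of the tiglate.

Step 17
Reactants: 23 C8 tiglate bis-silyl ether
Product: 24 C1,C13-diol
Conditions: HF·pyridine, excess pyridine, THF, 0 °C → rt
Reagents that add atoms: none
Why: Fluoride-induced cleavage of both silyl ethers; excess pyridine buffers the reagent so that the trisubstituted epoxide is not opened by acid or by the liberated C1 hydroxyl.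

Step 18
Reactants: 24 C1,C13-diol
Product: 25 target CNP0159184.1
Conditions: Ac2O (1.1 equiv), 2,4,6-collidine, CH2Cl2, −20 → 0 °C
Reagents that add atoms: acetic anhydride, CC(=O)OC(C)=O
Why: Chemoselective acylation: the primary allylic C13 hydroxyl reacts far faster with one equivalent of anhydride and a hindered base than the secondary C1 hydroxyl flanked by the C10 methyl branch.

## Compound list

1 | neryl acetate, (2Z)-3,7-dimethylocta-2,6-dien-1-yl acetate | CC(C)=CCC/C(C)=C\COC(C)=O | starting material
2 | secondary ozonide of the 6,7-alkene of 1 (ozonide carbon unassigned) | CC1(C)OOC(CC/C(C)=C\COC(C)=O)O1 | intermediate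
3 | (2Z)-3-methyl-6-oxohex-2-en-1-yl acetate | O=CCC/C(C)=C\COC(C)=O | intermediate
4 | (E)-crotylboronic acid pinacol ester | C/C=C/CB1OC(C)(C)C(C)(C)O1 | starting material
5 | (2Z,6S,7R)-6-hydroxy-3,7-dimethylnona-2,8-dien-1-yl acetate | C=C[C@@H](C)[C@@H](O)CC/C(C)=C\COC(C)=O | intermediate
6 | (2Z,6S,7R)-3,7-dimethyl-6-(triethylsilyloxy)nona-2,8-dien-1-yl acetate | C=C[C@@H](C)[C@@H](O[Si](CC)(CC)CC)CC/C(C)=C\COC(C)=O | intermediate
7 | (2Z,6S,7R)-3,7-dimethyl-6-(triethylsilyloxy)nona-2,8-dien-1-ol | C=C[C@@H](C)[C@@H](O[Si](CC)(CC)CC)CC/C(C)=C\CO | intermediate
8 | [(2S,3R)-3-methyl-3-[(3S,4R)-4-methyl-3-(triethylsilyloxy)hex-5-en-1-yl]oxiran-2-yl]methanol | C=C[C@@H](C)[C@@H](O[Si](CC)(CC)CC)CC[C@@]1(C)O[C@H]1CO | intermediate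
9 | (2R,3R)-3-methyl-3-[(3S,4R)-4-methyl-3-(triethylsilyloxy)hex-5-en-1-yl]oxirane-2-carbaldehyde | C=C[C@@H](C)[C@@H](O[Si](CC)(CC)CC)CC[C@@]1(C)O[C@H]1C=O | intermediate
10 | tert-butyldimethyl(prop-2-yn-1-yloxy)silane | C#CCO[Si](C)(C)C(C)(C)C | starting material
11 | propargylic alcohols, (1S,4R,5S,10R), both C6 epimers | C=C[C@@H](C)[C@@H](O[Si](CC)(CC)CC)CC[C@@]1(C)O[C@H]1C(O)C#CCO[Si](C)(C)C(C)(C)C | intermediate
12 | epoxy ynone, C6 ketone, (1S,4R,5R,10R) | C=C[C@@H](C)[C@@H](O[Si](CC)(CC)CC)CC[C@@]1(C)O[C@H]1C(=O)C#CCO[Si](C)(C)C(C)(C)C | intermediate
13 | (6R)-propargylic alcohol, (1S,4R,5S,6R,10R) | C=C[C@@H](C)[C@@H](O[Si](CC)(CC)CC)CC[C@@]1(C)O[C@H]1[C@H](O)C#CCO[Si](C)(C)C(C)(C)C | intermediate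
14 | (6R)-propargylic methanesulfonate | C=C[C@@H](C)[C@@H](O[Si](CC)(CC)CC)CC[C@@]1(C)O[C@H]1[C@H](OS(C)(=O)=O)C#CCO[Si](C)(C)C(C)(C)C | intermediate
15 | (aR)-2,3-allenoic acid, C6H=C7=C11(CH2OTBS)CO2H, (1S,4R,5S,10R) | C=C[C@@H](C)[C@@H](O[Si](CC)(CC)CC)CC[C@@]1(C)O[C@H]1C([H])=[C@]=C(CO[Si](C)(C)C(C)(C)C)C(=O)O | intermediate
16 | 4-iodobutenolide with C8=C9 alkene, (1S,4R,5S,6R,10R) | C=C[C@@H](C)[C@@H](O[Si](CC)(CC)CC)CC[C@@]1(C)O[C@H]1[C@H]1OC(=O)C(CO[Si](C)(C)C(C)(C)C)=C1I | intermediate
17 | B-(C8-alkyl)-9-borabicyclo[3.3.1]nonane from 16 | C(C[C@@H](C)[C@@H](O[Si](CC)(CC)CC)CC[C@@]1(C)O[C@H]1[C@H]1OC(=O)C(CO[Si](C)(C)C(C)(C)C)=C1I)B1C2CCCC1CCC2 | intermediate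
18 | C8 primary alcohol, (1S,4R,5S,6R,10R) | OCC[C@@H](C)[C@@H](O[Si](CC)(CC)CC)CC[C@@]1(C)O[C@H]1[C@H]1OC(=O)C(CO[Si](C)(C)C(C)(C)C)=C1I | intermediate
19 | seco C8 aldehyde, (1S,4R,5S,6R,10R) | O=CC[C@@H](C)[C@@H](O[Si](CC)(CC)CC)CC[C@@]1(C)O[C@H]1[C@H]1OC(=O)C(CO[Si](C)(C)C(C)(C)C)=C1I | intermediate
20 | C7 alkenylchromium dichloride (trivalent chromium) from 19 | O=CC[C@@H](C)[C@@H](O[Si](CC)(CC)CC)CC[C@@]1(C)O[C@H]1[C@H]1OC(=O)C(CO[Si](C)(C)C(C)(C)C)=C1[Cr](Cl)Cl | intermediate
21 | ten-membered C8 alcohol, bis-silyl ether, (1S,4R,5S,6S,8S,10R) | O[C@H]1C[C@@H](C)[C@@H](O[Si](CC)(CC)CC)CC[C@@]2(C)O[C@H]2[C@H]2OC(=O)C(CO[Si](C)(C)C(C)(C)C)=C12 | intermediate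
22 | tigloyl chloride, (E)-2-methylbut-2-enoyl chloride | C/C=C(\C)C(Cl)=O | starting material
23 | C8 tiglate, bis-silyl ether, (1S,4R,5S,6S,8S,10R) | C/C=C(\C)C(=O)O[C@H]1C[C@@H](C)[C@@H](O[Si](CC)(CC)CC)CC[C@@]2(C)O[C@H]2[C@H]2OC(=O)C(CO[Si](C)(C)C(C)(C)C)=C12 | intermediate
24 | C8 tiglate C1,C13-diol | C/C=C(\C)C(=O)O[C@H]1C[C@@H](C)[C@@H](O)CC[C@@]2(C)O[C@H]2[C@H]2OC(=O)C(CO)=C12 | intermediate
25 | CNP0159184.1, (1S,4R,5S,6S,8S,10R) | C/C=C(\C)C(=O)O[C@H]1C[C@@H](C)[C@@H](O)CC[C@@]2(C)O[C@H]2[C@H]2OC(=O)C(COC(C)=O)=C12 | target

## Step count and least certain steps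

Total: 18 steps. Longest linear sequence: 18 steps (1 → 25); 4, 10 and 22 are bought.

**Step 15 (key step).** The most likely failure is poor or reversed facial selectivity in the addition to the aldehyde, because C8 is set only by the conformation of the closing medium ring. Intermolecular coupling, reduction of the C–I bond and loss of the C6 carboxylate from the alkenylmetal are further risks. Fallback: the route sets out from 19; if the ring closure gives mainly the 8R alcohol, the C8 epimer of 21 F1, this is esterified with tiglic acid under Mitsunobu conditions (PPh3, diisopropyl azodicarboxylate, toluene). The stereospecific inversion at C8 replaces substrate control and returns to the route at 23.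

**Step 11.** Once the allene is formed, the epoxide becomes allylic and may be ionised by zerovalent palladium; β-silyloxy elimination from the allenylpalladium intermediate is a second risk. Fallback without palladium: from 12, reduction with Ru[(R,R)-TsDPEN](p-cymene) in i-PrOH gives the (6S)-propargylic alcohol F2. Alkylation with iodomethyltributylstannane and KH gives the tributylstannylmethyl ether F3. n-BuLi at −78 °C triggers tin–lithium exchange and a suprafacial Still–Wittig [2,3] rearrangement to the allenylmethanol F4. Dess–Martin oxidation gives the allenal F5, and NaClO2/NaH2PO4 with 2-methylbut-2-ene gives acid 15, where the route is rejoined. The suprafacial shift from the (6S) ether gives the same allene axis as the antarafacial palladium step from the (6R) sulfonate.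

**Step 13.** The oxidant may attack the vinylogous acyl iodide, or the borane may reduce the lactone carbonyl slowly. Fallback: from 16, aldehyde-selective Wacker-type oxidation of the terminal alkene (PdCl2(PhCN)2, CuCl2, AgNO2, t-BuOH/MeNO2, O2) gives 19 directly, with no boron reagent and no basic oxidant.

**Step 2.** Enantiofacial discrimination by the phosphoric acid may be insufficient for an unbranched aliphatic aldehyde. Fallback: from 3, stoichiometric Brown crotylation with (E)-crotyldiisopinocampheylborane made from (−)-α-pinene at −78 °C gives 5. This moves the chirality from a hydrogen-bonding catalyst to the ligands on boron.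

## Further compounds

F1 | step 15 | (8R) epimer of ten-membered alcohol 21 | O[C@@H]1C[C@@H](C)[C@@H](O[Si](CC)(CC)CC)CC[C@@]2(C)O[C@H]2[C@H]2OC(=O)C(CO[Si](C)(C)C(C)(C)C)=C12
F2 | step 11 | (6S)-propargylic alcohol, C6 epimer of 13 | C=C[C@@H](C)[C@@H](O[Si](CC)(CC)CC)CC[C@@]1(C)O[C@H]1[C@@H](O)C#CCO[Si](C)(C)C(C)(C)C
F3 | step 11 | (6S)-propargylic tributylstannylmethyl ether | C=C[C@@H](C)[C@@H](O[Si](CC)(CC)CC)CC[C@@]1(C)O[C@H]1[C@@H](OC[Sn](CCCC)(CCCC)CCCC)C#CCO[Si](C)(C)C(C)(C)C
F4 | step 11 | (aS)-allenylmethanol, C6H=C7=C11(CH2OTBS)CH2OH | C=C[C@@H](C)[C@@H](O[Si](CC)(CC)CC)CC[C@@]1(C)O[C@H]1C([H])=[C@]=C(CO[Si](C)(C)C(C)(C)C)CO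
F5 | step 11 | (aR)-allenal, C6H=C7=C11(CH2OTBS)CHO | C=C[C@@H](C)[C@@H](O[Si](CC)(CC)CC)CC[C@@]1(C)O[C@H]1C([H])=[C@]=C(CO[Si](C)(C)C(C)(C)C)C=O
F0 | step 13 | none | none
F0 | step 2 | none | none
A1 | alternative 1 | ten-membered (Z,E)-dienone with C6 ketone and C8 p-methoxybenzyl ether | COc1ccc(CO[C@H]2C/C(C)=C/CC/C(C)=C\C(=O)C2)cc1
A2 | alternative 2 | ten-membered 1,6-diketone with C4 carbinol and C8 silyl ether | CC(C)(C)[Si](C)(C)O[C@H]1C[C@@H](C)C(=O)CC[C@@](C)(O)CC(=O)C1
A3 | alternative 3 | ten-membered C1 ketone with Z alkene at C4–C5 and fused dihydrofuran | COc1ccc(CO[C@H]2C[C@@H](C)C(=O)CC/C(C)=C\[C@H]3OCC(CO[Si](C)(C)C(C)(C)C)=C23)cc1
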